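The route (labdane numbering) rests on reading C20–C10–C9–C8=C7 as the γ,δ-unsaturated acid retron of an Ireland–Claisen rearrangement. In ring B the C7=C8 alkene lies allylic to the C9–C10 bond that joins tertiary C9 and quaternary C10. The precursor is therefore not a decalin. It is ring A fused to a δ-lactone (C20 carbonyl, oxygen on C7), and C7 carries the complete E-trisubstituted side chain. The silyl ketene acetal of this lactone rearranges through a forced boat: C7–O breaks, C9–C10 forms, ring B closes and the alkene lands at C7=C8. The single carbinol centre C7 is traded for C9 and C10. C20 is then reduced to methyl, and the ring A oxygens follow under substrate control.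

Key step: step 9

Remark: labdane numbering is used for all compounds (ring A = C1–C5 and C10; ring B = C5–C10; side chain C11–C16; C17 on C8; C18 and C19 on C4; C20 on C10). The target belongs to the ent series, (2S,3R,5S,9R,10S). 4-Methylpent-1-en-3-one is taken as purchasable.

Step 1
Reactants: 1 geraniol
Product: 2 geranyl tert-butyldimethylsilyl ether
Conditions: TBSCl, imidazole, DMF, rt
Reagents that add atoms: tert-butyldimethylsilyl chloride, CC(C)(C)[Si](C)(C)Cl
Why: Standard silylation masks the C15 hydroxyl with a group that should tolerate the later enolate, hydride and oxidation steps and that leaves together with the ketal in step 14.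

Step 2
Reactants: 2 geranyl tert-butyldimethylsilyl ether
Product: 4 (2E,6E)-8-(tert-butyldimethylsilyloxy)-2,6-dimethylocta-2,6-dienal, via allylic alcohol 3 (not isolated)
Conditions: SeO2 (cat.), t-BuOOH, CH2Cl2, 0 °C to rt; crude material then MnO2, CH2Cl2, rt
Reagents that add atoms: tert-butyl hydroperoxide, CC(C)(C)OO (terminal oxygen source); selenium dioxide, O=[Se]=O (catalytic oxygen carrier)
Why: The Riley allylic oxidation (ene reaction, then [2,3]-shift) attacks the more electron-rich terminal alkene at its E-methyl group, and MnO2 converges alcohol and aldehyde on enal 4, which fixes the E geometry of the future C8=C9 bond.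

Step 3
Reactants: 4 (2E,6E)-8-(tert-butyldimethylsilyloxy)-2,6-dimethylocta-2,6-dienal
Product: 5 (4R,5E,9E)-11-(tert-butyldimethylsilyloxy)-5,9-dimethylundeca-1,5,9-trien-4-ol
Conditions: B-allyldiisopinocampheylborane derived from (−)-α-pinene, Et2O, −78 °C; then NaOH, H2O2
Reagents that add atoms: B-allyldiisopinocampheylborane from (−)-α-pinene, C=CCB([C@H]1C[C@H]2C[C@@H]([C@@H]1C)C2(C)C)[C@H]1C[C@H]2C[C@@H]([C@@H]1C)C2(C)C
Why: Brown allylboration through a closed chair transition state adds 1,2 to the enal, and this antipode of the reagent should give the (R)-carbinol, the future C7 and the only stereocentre of the route set by a reagent.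

Step 4
Reactants: 5 (4R,5E,9E)-11-(tert-butyldimethylsilyloxy)-5,9-dimethylundeca-1,5,9-trien-4-ol
Product: 6 acrylate ester of 5
Conditions: acryloyl chloride, Et3N, DMAP (cat.), CH2Cl2, 0 °C
Reagents that add atoms: acryloyl chloride, C=CC(=O)Cl
Why: Simple O-acylation brings in C20 and C10 without touching the carbinol configuration.

Step 5
Reactants: 6 acrylate ester of 5
Product: 7 (6R)-6-alkenyl-5,6-dihydro-2H-pyran-2-one
Conditions: second-generation Grubbs catalyst RuCl2(=CHPh)(PCy3)(SIMes) (5 mol %), CH2Cl2, 40 °C
Reagents that add atoms: none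
Why: Ring-closing metathesis joins the two monosubstituted alkenes to the six-membered unsaturated lactone, while the trisubstituted alkenes are too hindered to compete.

Step 6
Reactants: 8 4-methylpent-1-en-3-one
Product: 9 4-methyl-3-(trimethylsilyloxy)penta-1,3-diene
Conditions: TMSOTf, Et3N, Et2O, 0 °C
Reagents that add atoms: trimethylsilyl trifluoromethanesulfonate, C[Si](C)(C)OS(=O)(=O)C(F)(F)F
Why: Soft enolisation can only remove the isopropyl methine hydrogen and stores the polymerisation-prone vinyl ketone as its cross-conjugated silyl dienol ether.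

Step 7
Reactants: 7 (6R)-6-alkenyl-5,6-dihydro-2H-pyran-2-one; 9 4-methyl-3-(trimethylsilyloxy)penta-1,3-diene
Product: 12 cis-fused keto lactone (3R,4aS,8aS)-3-alkenyl-5,5-dimethylhexahydro-1H-isochromene-1,6(5H)-dione, via lithium dienolate 10 (not isolated), via lactone enolate 11 (not isolated)
Conditions: 9, MeLi, THF, 0 °C; then 7, −78 to 0 °C; then H2O
Reagents that add atoms: none
Why: In this double Michael annulation (Michael–Michael ring closure, a stepwise formal [4+2]) the tertiary carbon C4 of dienolate 10 adds to C5 of the pentenolide anti to the C7 substituent (the usual trans-4,6 outcome of axial attack), and enolate 11 then closes ring A by 6-endo-trig addition of C10 to the liberated vinyl ketone on the face of C4, giving a cis fusion whose C10 centre is erased again in step 9 so that any C10 epimer converges there.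

Step 8
Reactants: 12 cis-fused keto lactone
Product: 13 ethylene ketal of 12 at C3
Conditions: TMSOCH2CH2OTMS, TMSOTf (cat.), CH2Cl2, −78 to −20 °C
Reagents that add atoms: 1,2-bis(trimethylsilyloxy)ethane, C[Si](C)(C)OCCO[Si](C)(C)C
Why: Noyori ketalisation under aprotic, low-temperature conditions masks the more acidic ketone, so that base can address only the lactone, and spares the allylic lactone C–O bond and the silyl ether.

Step 9
Reactants: 13 ethylene ketal of 12 at C3
Product: 15 tert-butyldimethylsilyl 15-(tert-butyldimethylsilyloxy)-3,3-ethylenedioxy-ent-labda-7,13E-dien-20-oate, via silyl ketene acetal 14 (not isolated)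
Conditions: LiN(iPr)2, THF/HMPA, −78 °C; TBSCl, −78 °C to rt; then toluene, 110 °C
Reagents that add atoms: tert-butyldimethylsilyl chloride, CC(C)(C)[Si](C)(C)Cl
Why: LiN(iPr)2 removes the tertiary C10–H of lactone 13 and O-silylation fixes the endocyclic ketene acetal 14, whose O–C20=C10 unit and C7–C8=C9 allyl unit form the six-atom array of an Ireland–Claisen [3,3]-sigmatropic shift, the closest known type being the Claisen contraction of silyl ketene acetals of alkenyl-substituted lactones and dioxanones to cycloalkene- and dihydropyran-carboxylic acids. Ring B (C5–C6–C7–C8–C9–C10) closes by suprafacial C9–C10 bond formation while the temporary lactone ring opens at C7–O, and because C5–C6 bridges the two termini only a boat-shaped, bicyclo[2.2.2]octane-like transition state is possible. C10: the alkenyl arm sits on the lactone face that carries H-5 (set in step 7) and C4 points away from it, so C9 bonds to that face, C20 is pushed to the opposite face and the decalin should be trans-fused. C9: in the boat the E-alkene holds C11 in the outside position next to C1, which makes C11 and C20 cis on ring B, so (7R) is relayed to (9R) and to the C10 configuration of 24 while C7 becomes sp2. The double bond is delivered regiospecifically to C7=C8 with its methyl group in place, so no positional olefin isomers should arise. The step needs enolisation at C10 only and O- rather than C-silylation, which are secured by the ketal at C3, the absence of any other acidic C–H and the TBSCl/HMPA protocol on a fully substituted enolate carbon.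

Step 10
Reactants: 15 silyl ester
Product: 16 C20 primary alcohol
Conditions: LiAlH4, Et2O, 0 °C to rt; then H2O
Reagents that add atoms: none
Why: Hydride reduction of the activated silyl ester reaches the neopentyl carbinol and leaves the ketal, the silyl ether and both alkenes untouched.

Step 11
Reactants: 16 C20 primary alcohol
Product: 17 C20 aldehyde
Conditions: Pr4N[RuO4] (5 mol %), N-methylmorpholine N-oxide, 4 Å molecular sieves, CH2Cl2, rt
Reagents that add atoms: none
Why: Ley–Griffith oxidation is neutral, stops at the non-enolisable aldehyde and does not attack trisubstituted alkenes.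

Step 12
Reactants: 17 C20 aldehyde
Product: 18 C20 aldehyde (E)-tosylhydrazone
Conditions: TsNHNH2, THF, 50 °C
Reagents that add atoms: p-toluenesulfonohydrazide, Cc1ccc(cc1)S(=O)(=O)NN
Why: Acid-free hydrazone condensation works even on a neopentyl aldehyde, and the C3 ketal prevents a second hydrazone.

Step 13
Reactants: 18 C20 aldehyde (E)-tosylhydrazone
Product: 20 15-(tert-butyldimethylsilyloxy)-3,3-ethylenedioxy-ent-labda-7,13E-diene, via alkyl diazene 19 (not isolated)
Conditions: catecholborane, CHCl3, 0 °C; then NaOAc·3H2O, reflux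
Reagents that add atoms: none
Why: In this Caglioti-type tosylhydrazone reduction the borane adds hydride to C=N, acetate triggers loss of sulfinate, and diazene 19 expels N2 to leave the C20 methyl group under conditions mild enough for the ketal, the silyl ether and the unconjugated alkenes.

Step 14
Reactants: 20 15-(tert-butyldimethylsilyloxy)-3,3-ethylenedioxy-ent-labda-7,13E-diene
Product: 21 15-hydroxy-ent-labda-7,13E-dien-3-one
Conditions: TsOH·H2O (cat.), acetone/H2O, rt
Reagents that add atoms: water, O
Why: Mild acid hydrolysis removes the sterically compressed ketal and the primary silyl ether in one operation without moving the C7=C8 bond.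

Step 15
Reactants: 21 15-hydroxy-ent-labda-7,13E-dien-3-one
Product: 23 (2S)-2,15-diacetoxy-ent-labda-7,13E-dien-3-one, via ketol 22 (not isolated)
Conditions: KN(SiMe3)2 (2.2 equiv), THF, −78 °C; 2-(phenylsulfonyl)-3-phenyloxaziridine, −78 °C; then Ac2O, DMAP, −78 °C to rt
Reagents that add atoms: 2-(phenylsulfonyl)-3-phenyloxaziridine, O=S(=O)(N1OC1c1ccccc1)c1ccccc1; acetic anhydride, CC(=O)OC(C)=O
Why: In this Davis enolate oxidation with in situ acylation C2 is the only enolisable position, the oxaziridine approaches the enolate from the face opposite the axial C20 and C4 methyl groups to give the equatorial (also thermodynamic) C2 alkoxide, and Ac2O caps this alkoxide and the C15 alkoxide in the same flask.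

Step 16
Reactants: 23 (2S)-2,15-diacetoxy-ent-labda-7,13E-dien-3-one
Product: 24 target, (2S,3R,5S,9R,10S)-2,15-diacetoxy-ent-labda-7,13E-dien-3-ol
Conditions: Li[HB(s-Bu)3] (L-Selectride), THF, −78 °C; then H2O
Reagents that add atoms: none
Why: Under steric approach control the bulky trialkylborohydride avoids the axial path past H-1 and H-5 and attacks C3 equatorially from the face of the C20 methyl group, which should give the axial C3 alcohol cis to the equatorial C2 acetate at a temperature at which both acetates survive.

Compound list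
1 | geraniol, (2E)-3,7-dimethylocta-2,6-dien-1-ol | CC(C)=CCC/C(C)=C/CO | starting material
2 | geranyl tert-butyldimethylsilyl ether | CC(C)=CCC/C(C)=C/CO[Si](C)(C)C(C)(C)C | intermediate
3 | (2E,6E)-8-(tert-butyldimethylsilyloxy)-2,6-dimethylocta-2,6-dien-1-ol | OC/C(C)=C/CC/C(C)=C/CO[Si](C)(C)C(C)(C)C | intermediate
4 | (2E,6E)-8-(tert-butyldimethylsilyloxy)-2,6-dimethylocta-2,6-dienal | O=C/C(C)=C/CC/C(C)=C/CO[Si](C)(C)C(C)(C)C | intermediate
5 | (4R,5E,9E)-11-(tert-butyldimethylsilyloxy)-5,9-dimethylundeca-1,5,9-trien-4-ol | C=CC[C@@H](O)/C(C)=C/CC/C(C)=C/CO[Si](C)(C)C(C)(C)C | intermediate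
6 | (4R,5E,9E)-11-(tert-butyldimethylsilyloxy)-5,9-dimethylundeca-1,5,9-trien-4-yl prop-2-enoate | C=CC[C@@H](OC(=O)C=C)/C(C)=C/CC/C(C)=C/CO[Si](C)(C)C(C)(C)C | intermediate
7 | (6R)-6-[(2E,6E)-8-(tert-butyldimethylsilyloxy)-6-methylocta-2,6-dien-2-yl]-5,6-dihydro-2H-pyran-2-one | O=C1C=CC[C@@H](O1)/C(C)=C/CC/C(C)=C/CO[Si](C)(C)C(C)(C)C | intermediate
8 | 4-methylpent-1-en-3-one (isopropyl vinyl ketone) | C=CC(=O)C(C)C | starting material
9 | 4-methyl-3-(trimethylsilyloxy)penta-1,3-diene | C=CC(O[Si](C)(C)C)=C(C)C | intermediate
10 | lithium 4-methylpenta-1,3-dien-3-olate | [Li+].[O-]C(C=C)=C(C)C | intermediate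
11 | lithium enolate of the first Michael adduct (C5 S, C7 R; C4 trans to the C7 alkenyl group) | [Li+].[O-]C1=C[C@@H](C(C)(C)C(=O)C=C)C[C@@H](O1)/C(C)=C/CC/C(C)=C/CO[Si](C)(C)C(C)(C)C | intermediate
12 | (3R,4aS,8aS)-3-[(2E,6E)-8-(tert-butyldimethylsilyloxy)-6-methylocta-2,6-dien-2-yl]-5,5-dimethylhexahydro-1H-isochromene-1,6(5H)-dione (cis-fused; H-5, H-10 and the C7 alkenyl group on one face) | O=C1O[C@@H](/C(C)=C/CC/C(C)=C/CO[Si](C)(C)C(C)(C)C)C[C@H]2[C@@H]1CCC(=O)C2(C)C | intermediate
13 | ethylene ketal of 12 at the ring ketone (labdane C3), (3R,4aS,8aS) | O=C1O[C@@H](/C(C)=C/CC/C(C)=C/CO[Si](C)(C)C(C)(C)C)C[C@H]2[C@@H]1CCC1(OCCO1)C2(C)C | intermediate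
14 | tert-butyldimethylsilyl ketene acetal of 13 (C10=C20 double bond; C5 and C7 as in 13) | CC(C)(C)[Si](C)(C)OC1=C2CCC3(OCCO3)C(C)(C)[C@H]2C[C@@H](O1)/C(C)=C/CC/C(C)=C/CO[Si](C)(C)C(C)(C)C | intermediate
15 | tert-butyldimethylsilyl 15-(tert-butyldimethylsilyloxy)-3,3-ethylenedioxy-ent-labda-7,13E-dien-20-oate (trans-decalin; H-5 anti to C20; C11 syn to C20; 5R,9R,10R by the sequence rule) | CC(C)(C)[Si](C)(C)OC/C=C(\C)CC[C@@H]1C(C)=CC[C@@H]2C(C)(C)C3(OCCO3)CC[C@@]12C(=O)O[Si](C)(C)C(C)(C)C | intermediate
16 | 15-(tert-butyldimethylsilyloxy)-3,3-ethylenedioxy-ent-labda-7,13E-dien-20-ol (5S,9R,10R; spatial arrangement as in 15) | CC(C)(C)[Si](C)(C)OC/C=C(\C)CC[C@@H]1C(C)=CC[C@@H]2C(C)(C)C3(OCCO3)CC[C@@]12CO | intermediate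
17 | 15-(tert-butyldimethylsilyloxy)-3,3-ethylenedioxy-ent-labda-7,13E-dien-20-al (5S,9R,10R) | CC(C)(C)[Si](C)(C)OC/C=C(\C)CC[C@@H]1C(C)=CC[C@@H]2C(C)(C)C3(OCCO3)CC[C@@]12C=O | intermediate
18 | (E)-p-toluenesulfonylhydrazone of 17 | CC(C)(C)[Si](C)(C)OC/C=C(\C)CC[C@@H]1C(C)=CC[C@@H]2C(C)(C)C3(OCCO3)CC[C@@]12/C=N/NS(=O)(=O)c1ccc(C)cc1 | intermediate
19 | C20 monoalkyl diazene | CC(C)(C)[Si](C)(C)OC/C=C(\C)CC[C@@H]1C(C)=CC[C@@H]2C(C)(C)C3(OCCO3)CC[C@@]12CN=N | intermediate
20 | (5S,9R,10S)-15-(tert-butyldimethylsilyloxy)-3,3-ethylenedioxy-ent-labda-7,13E-diene | CC(C)(C)[Si](C)(C)OC/C=C(\C)CC[C@@H]1C(C)=CC[C@@H]2C(C)(C)C3(OCCO3)CC[C@@]12C | intermediate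
21 | (5S,9R,10S)-15-hydroxy-ent-labda-7,13E-dien-3-one | OC/C=C(\C)CC[C@@H]1C(C)=CC[C@@H]2C(C)(C)C(=O)CC[C@@]12C | intermediate
22 | (2S,5S,9R,10S)-2,15-dihydroxy-ent-labda-7,13E-dien-3-one (equatorial C2 hydroxyl, anti to C20; present in the flask as its potassium alkoxides) | OC/C=C(\C)CC[C@@H]1C(C)=CC[C@@H]2C(C)(C)C(=O)[C@@H](O)C[C@@]12C | intermediate
23 | (2S,5S,9R,10S)-2,15-diacetoxy-ent-labda-7,13E-dien-3-one | CC(=O)OC/C=C(\C)CC[C@@H]1C(C)=CC[C@@H]2C(C)(C)C(=O)[C@@H](OC(C)=O)C[C@@]12C | intermediate
24 | (2S,3R,5S,9R,10S)-2,15-diacetoxy-ent-labda-7,13E-dien-3-ol (CNP0254679.1) | CC(=O)OC/C=C(\C)CC[C@@H]1C(C)=CC[C@@H]2C(C)(C)[C@@H](O)[C@@H](OC(C)=O)C[C@@]12C | target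

Total step count: 16. Longest linear sequence: 15 (steps 1–5 and 7–16, from geraniol).

Steps most likely to fail

Step 9. Enolisation of the hindered tertiary C10–H may be slow or incomplete. C-silylation or hydrolysis of the ketene acetal may intervene, or thermal decomposition may outrun the strained boat transition state. The fallback runs the same bond reorganisation on a neutral, base-free substrate at the aldehyde oxidation level. It sets out from 13. i-Bu2AlH (CH2Cl2, −78 °C) should give the lactol F1. Mesylation–elimination (MsCl, Et3N, CH2Cl2, 0 °C to reflux) should then give the bicyclic enol ether F2, a 2-alkenyl-3,4-dihydro-2H-pyran. Thermolysis (o-xylene, sealed tube, 180–200 °C) should bring about the aliphatic Claisen rearrangement through the same boat. This leads directly to aldehyde 17, where the route is rejoined and steps 10 and 11 fall away.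

Step 7. The basic dienolate may deprotonate pentenolide 7 at C6 and open it to the dienoate, or it may add 1,2. The second Michael addition may also stall, or the liberated vinyl ketone may oligomerise. The fallback replaces the anionic manifold by acid catalysis and sets out from 7 and 9. With HNTf2 (cat.) or a mixed AlBr3/AlMe3 Lewis acid (CH2Cl2/toluene, −78 to −20 °C), silyloxydiene 9 should engage 7 in a Mukaiyama–Michael-initiated Diels–Alder reaction on the same face. This gives the trimethylsilyl enol ether F3, which aqueous citric acid hydrolyses to 12, where the route is rejoined.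

Step 16. Facial selectivity of hydride delivery may be poor because the axial C4 methyl group flanks the equatorial trajectory, and the acetate may migrate or be lost at the alkoxide stage. The fallback changes the control element from substrate to catalyst and changes the end game from a late reduction to a late site-selective acylation. It sets out from ketol 22, isolated by omitting the Ac2O quench in step 15. Corey–Bakshi–Shibata reduction follows, using (R)-2-methyl-CBS-oxazaborolidine and catecholborane in toluene at −78 to −40 °C, with the quaternary C4 acting as the large group. It should give the 2,3-cis triol F4. Controlled acetylation (Ac2O, pyridine, 0 °C) of the primary C15 and equatorial C2 hydroxyls leaves the axial neopentyl C3 hydroxyl free and should give 24.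

Further compounds
F1 | step 9 | lactol from 13 (C20 hemiacetal, anomer mixture; C5, C7, C10 as in 13) | OC1O[C@@H](/C(C)=C/CC/C(C)=C/CO[Si](C)(C)C(C)(C)C)C[C@H]2[C@@H]1CCC1(OCCO1)C2(C)C
F2 | step 9 | bicyclic enol ether (C10=C20, 2-alkenyl-3,4-dihydro-2H-pyran; C5 and C7 as in 13) | C1=C2CCC3(OCCO3)C(C)(C)[C@H]2C[C@@H](O1)/C(C)=C/CC/C(C)=C/CO[Si](C)(C)C(C)(C)C
F3 | step 7 | trimethylsilyl enol ether (C2=C3) of keto lactone 12 | O=C1O[C@@H](/C(C)=C/CC/C(C)=C/CO[Si](C)(C)C(C)(C)C)C[C@H]2[C@@H]1CC=C(O[Si](C)(C)C)C2(C)C
F4 | step 16 | (2S,3R,5S,9R,10S)-ent-labda-7,13E-diene-2,3,15-triol | OC/C=C(\C)CC[C@@H]1C(C)=CC[C@@H]2C(C)(C)[C@@H](O)[C@@H](O)C[C@@]12C
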